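**Retrosynthetic overview**

- The isocoumarin is cut across both of its rings at once: a Diels–Alder reaction of Brassard's diene with a 2,4-diynoate, followed in the same flask by aromatisation and 6-endo-dig lactonisation, builds the benzene and pyranone rings together. The 8-OH/6-OMe pattern comes from the diene, so no phenol protection is needed.
- The diynoate comes from an sp–sp coupling of an alkynyl α-hydroxy-γ-butyrolactone with methyl 3-bromopropiolate.
- The butyrolactone comes from a 1,2,4-triol by primary-selective oxidative lactonisation.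
- The triol comes from a catalyst-controlled propargylation of a dichloromethyl ketone (sets the quaternary carbinol). The secondary carbinol and the ketone come from a chiral-pool dioxolane ester and LiCHCl2.
- Ring order: butyrolactone first (step 3), then benzene and pyranone together (step 7).

Assumption: compounds 1, 3 and 11 are taken as catalogue chemicals (1 is the acetonide ester derived from L-malic acid).

**Route**

Step 1
Reactants: 1 methyl 2-[(4S)-2,2-dimethyl-1,3-dioxolan-4-yl]acetate
Product: 2 1,1-dichloro-3-[(4S)-2,2-dimethyl-1,3-dioxolan-4-yl]propan-2-one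
Conditions: CH2Cl2 (2.5 equiv), n-BuLi (2.2 equiv), THF, −100 °C, 30 min; add 1, −100 → −78 °C, 1 h; AcOH/THF quench at −78 °C
Reagents that add atoms: dichloromethane, ClCCl
Why: Carbenoid acylation (Claisen-type) of LiCHCl2 by the methyl ester stops at the ketone because the tetrahedral adduct and the derived α,α-dichloro enolate do not add a second carbenoid at −78 °C, and the dioxolane stereocentre from the chiral pool is not touched.

Step 2
Reactants: 2 1,1-dichloro-3-[(4S)-2,2-dimethyl-1,3-dioxolan-4-yl]propan-2-one; 3 allenylboronic acid pinacol ester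
Product: 5 (2S,4S)-4-(dichloromethyl)hept-6-yne-1,2,4-triol, via carbinol acetonide 4 (not isolated)
Conditions: 3 (1.5 equiv), 3,3′-dibromo-1,1′-bi-2-naphthol (10 mol %, the enantiomer that gives the (2S) carbinol 4), PhMe (2 M), 40 °C, 24 h; then 1 M HCl/MeOH (1:4), 23 °C, 3 h
Reagents that add atoms: none
Why: Proposed new method: chiral-biphenol-catalysed propargylation of a ketone by an allenylboronate (closest known reaction types: 3,3′-dibromo-BINOL-catalysed allenylboronate additions to aryl methyl ketones, and aminophenol–boron-catalysed allyl additions to dichloromethyl ketones), in which the boron-bound chiral diol delivers the allenyl group by SE2′ through a closed six-membered transition state with the bulky, electron-poor CHCl2 group in the place of the aryl group, so the catalyst rather than the remote dioxolane centre sets the new (S) carbinol; the base-free medium avoids enolisation of the acidic ketone, and the acid work-up frees the carbinol from boron and cleaves the acetonide.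

Step 3
Reactants: 5 (2S,4S)-4-(dichloromethyl)hept-6-yne-1,2,4-triol
Product: 7 (3S,5S)-5-(dichloromethyl)-3-hydroxy-5-(prop-2-yn-1-yl)oxolan-2-one, via lactol 6 (not isolated)
Conditions: 2,2,6,6-tetramethylpiperidin-1-oxyl (0.2 equiv), PhI(OAc)2 (2.5 equiv), CH2Cl2, 23 °C, 8 h
Reagents that add atoms: none
Why: TEMPO/PhI(OAc)2 oxidative lactonisation of a 1,4-diol: the oxoammonium ion oxidises only the primary alcohol, the aldehyde is trapped by the tertiary hydroxyl as the five-membered lactol 6 and oxidised again to the lactone, while the secondary alcohol, both stereocentres, the alkyne and the CHCl2 group are untouched and the weakly acidic medium keeps the dichloromethyl carbinol from closing to a chloro-epoxide.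

Step 4
Reactants: 8 methyl propiolate
Product: 9 methyl 3-bromopropiolate
Conditions: NBS (1.1 equiv), AgNO3 (0.1 equiv), acetone, 23 °C, 2 h, dark; used after short-path distillation
Reagents that add atoms: N-bromosuccinimide, O=C1CCC(=O)N1Br
Why: Silver-acetylide-mediated electrophilic bromination of a terminal alkyne, the standard route to 1-bromoalkynes.

Step 5
Reactants: 7 (3S,5S)-5-(dichloromethyl)-3-hydroxy-5-(prop-2-yn-1-yl)oxolan-2-one; 9 methyl 3-bromopropiolate
Product: 10 methyl 6-[(2S,4S)-2-(dichloromethyl)-4-hydroxy-5-oxooxolan-2-yl]hexa-2,4-diynoate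
Conditions: PdCl2(PPh3)2 (3 mol %), CuI (6 mol %), i-Pr2NH (2 equiv), THF, 0 °C, slow addition of 9 (1.3 equiv), argon
Reagents that add atoms: none
Why: Cadiot–Chodkiewicz-type sp–sp cross-coupling in its Pd/Cu-catalysed form (oxidative addition of the electron-poor bromoalkyne to zerovalent palladium, transmetalation from the copper acetylide of 7, reductive elimination), with a hindered amine that spares the lactone and the ynoate; no stereocentre is involved and the tertiary oxygen is acylated, so no chloro-epoxide can form.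

Step 6
Reactants: 11 methyl (E)-3-methoxybut-2-enoate
Product: 12 (E)-1,3-dimethoxy-1-(trimethylsilyloxy)buta-1,3-diene (Brassard's diene)
Conditions: LiN(i-Pr)2 (1.1 equiv), THF, −78 °C, 45 min; Me3SiCl (1.2 equiv), −78 → 0 °C; filter, distil
Reagents that add atoms: chlorotrimethylsilane, C[Si](C)(C)Cl
Why: γ-Deprotonation of the vinylogous ester to the extended enolate and O-silylation give the silyl ketene acetal diene.

Step 7
Reactants: 10 methyl 6-[(2S,4S)-2-(dichloromethyl)-4-hydroxy-5-oxooxolan-2-yl]hexa-2,4-diynoate; 12 (E)-1,3-dimethoxy-1-(trimethylsilyloxy)buta-1,3-diene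
Product: 15 (3S,5R)-5-(dichloromethyl)-3-hydroxy-5-[(8-hydroxy-6-methoxy-1-oxo-1H-isochromen-3-yl)methyl]oxolan-2-one, via cycloadduct 13 (not isolated), via alkynyl salicylate 14 (not isolated)
Conditions: 12 (3 equiv), PhMe, 85 °C, 12 h; then in the same flask CF3CO2H/ClCH2CH2Cl (1:4), Cu(OSO2CF3)2 (10 mol %), H2O (3 equiv), 50 °C, 4 h
Reagents that add atoms: none
Why: Proposed new method: a regioselective Diels–Alder reaction of the ketene-acetal diene with the ester-bearing triple bond of the diynoate (nucleophilic diene CH2 terminus to the β-carbon) gives 13, loss of methanol aromatises it to the salicylate 14 with the free OH ortho and the OMe para to the ester, and acid/Cu(OSO2CF3)2 then drives 6-endo-dig attack of the ester carbonyl oxygen on the ortho alkyne with loss of the ester methyl group, so the benzene and pyranone rings form in one flask (closest known reaction types: Brassard-diene/alkynoate benzannulation to resorcylates, and acid-promoted 6-endo cyclisation of methyl o-alkynylbenzoates to isocoumarins); both stereocentres are spectators, and the descriptor of the quaternary centre changes from S to R only through CIP priorities.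

**Compound list**

1 | methyl 2-[(4S)-2,2-dimethyl-1,3-dioxolan-4-yl]acetate | COC(=O)C[C@H]1COC(C)(C)O1 | starting material
2 | 1,1-dichloro-3-[(4S)-2,2-dimethyl-1,3-dioxolan-4-yl]propan-2-one | ClC(Cl)C(=O)C[C@H]1COC(C)(C)O1 | intermediate
3 | allenylboronic acid pinacol ester (4,4,5,5-tetramethyl-2-(propa-1,2-dien-1-yl)-1,3,2-dioxaborolane) | C=C=CB1OC(C)(C)C(C)(C)O1 | starting material
4 | (2S)-1,1-dichloro-2-{[(4S)-2,2-dimethyl-1,3-dioxolan-4-yl]methyl}pent-4-yn-2-ol | C#CC[C@@](O)(C(Cl)Cl)C[C@H]1COC(C)(C)O1 | intermediate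
5 | (2S,4S)-4-(dichloromethyl)hept-6-yne-1,2,4-triol | C#CC[C@@](O)(C(Cl)Cl)C[C@H](O)CO | intermediate
6 | (3S,5S)-5-(dichloromethyl)-5-(prop-2-yn-1-yl)oxolane-2,3-diol (lactol, both anomers) | C#CC[C@@]1(C(Cl)Cl)C[C@H](O)C(O)O1 | intermediate
7 | (3S,5S)-5-(dichloromethyl)-3-hydroxy-5-(prop-2-yn-1-yl)oxolan-2-one | C#CC[C@@]1(C(Cl)Cl)C[C@H](O)C(=O)O1 | intermediate
8 | methyl propiolate | C#CC(=O)OC | starting material
9 | methyl 3-bromopropiolate | BrC#CC(=O)OC | intermediate
10 | methyl 6-[(2S,4S)-2-(dichloromethyl)-4-hydroxy-5-oxooxolan-2-yl]hexa-2,4-diynoate | COC(=O)C#CC#CC[C@@]1(C(Cl)Cl)C[C@H](O)C(=O)O1 | intermediate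
11 | methyl (E)-3-methoxybut-2-enoate | CO/C(C)=C/C(=O)OC | starting material
12 | (E)-1,3-dimethoxy-1-(trimethylsilyloxy)buta-1,3-diene | C=C(OC)/C=C(OC)/O[Si](C)(C)C | intermediate
13 | methyl 2-{3-[(2S,4S)-2-(dichloromethyl)-4-hydroxy-5-oxooxolan-2-yl]prop-1-yn-1-yl}-4,6-dimethoxy-6-(trimethylsilyloxy)cyclohexa-1,4-diene-1-carboxylate (ketal carbon unassigned) | COC(=O)C1=C(C#CC[C@@]2(C(Cl)Cl)C[C@H](O)C(=O)O2)CC(OC)=CC1(OC)O[Si](C)(C)C | intermediate
14 | methyl 2-{3-[(2S,4S)-2-(dichloromethyl)-4-hydroxy-5-oxooxolan-2-yl]prop-1-yn-1-yl}-6-hydroxy-4-methoxybenzoate | COC(=O)c1c(O)cc(OC)cc1C#CC[C@@]2(C(Cl)Cl)C[C@H](O)C(=O)O2 | intermediate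
15 | (3S,5R)-5-(dichloromethyl)-3-hydroxy-5-[(8-hydroxy-6-methoxy-1-oxo-1H-isochromen-3-yl)methyl]oxolan-2-one | COc1cc(O)c2c(=O)oc(C[C@@]3(C(Cl)Cl)C[C@H](O)C(=O)O3)cc2c1 | target

**Step count and risks**

Total step count: 7. Longest linear sequence: 5 (steps 1, 2, 3, 5, 7).

The three steps most likely to fail:

- **Step 2.** The ketone lies outside the reported scope of the catalyst, the uncatalysed background addition may erode selectivity, and the facial sense is to be established on the first run. It has to be confirmed on 7 by an NOE between H-3 and the propargylic CH2. Fallback, from 2 back to 7: drop catalyst control and resolve the carbinol centre as a diastereomer. Addition of 3 to 2 without chiral catalyst (neat, 80 °C) gives 4 together with its epimer (2R)-1,1-dichloro-2-{[(4S)-2,2-dimethyl-1,3-dioxolan-4-yl]methyl}pent-4-yn-2-ol F1. The same acid work-up turns F1 into (2S,4R)-4-(dichloromethyl)hept-6-yne-1,2,4-triol F2, and the step 3 oxidation turns it into (3S,5R)-5-(dichloromethyl)-3-hydroxy-5-(prop-2-yn-1-yl)oxolan-2-one F3. Because the (3S) centre is fixed by the chiral pool, 7 and F3 are cis/trans diastereomeric lactones and are separated on silica, and the route resumes at 7.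

- **Step 5.** The bromopropiolate is labile and amines can add to it; homocoupling also competes. Fallback, from 7 back to 10: build the ester by carbonylation instead of bringing it in with the bromoalkyne. Coupling of 7 with commercial (bromoethynyl)triisopropylsilane under the step 5 catalysts gives (3S,5S)-5-(dichloromethyl)-3-hydroxy-5-[5-(triisopropylsilyl)penta-2,4-diyn-1-yl]oxolan-2-one F4. Bu4NF buffered with AcOH (THF, 0 °C) gives (3S,5S)-5-(dichloromethyl)-3-hydroxy-5-(penta-2,4-diyn-1-yl)oxolan-2-one F5. Oxidative methoxycarbonylation of the terminal alkyne (PdCl2 catalyst, CuCl2, NaOAc, CO 1 atm, MeOH, 23 °C) then gives 10.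

- **Step 7.** The diene may add to the distal triple bond or in a conjugate sense, and the cyclisation of the hydrogen-bonded salicylate may be slow. Fallback, from 7 directly to 15: use a benzoic acid C–H annulation instead of the cycloaddition. NBS/AgNO3 converts 7 into (3S,5S)-5-(3-bromoprop-2-yn-1-yl)-5-(dichloromethyl)-3-hydroxyoxolan-2-one F6. Commercial 2-hydroxy-4-methoxybenzoic acid with K2CO3 (1 equiv, DMSO) adds anti across the bromoalkyne to give (1Z)-1-bromo-3-[(2R,4S)-2-(dichloromethyl)-4-hydroxy-5-oxooxolan-2-yl]prop-1-en-2-yl 2-hydroxy-4-methoxybenzoate F7. Pd(OAc)2/PCy3 with K2CO3 at 100 °C then inserts zerovalent palladium into the vinyl C–Br bond and closes the pyranone by C–H functionalisation at the only free ortho position, giving 15.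

**Further compounds**

F1 | step 2 | (2R)-1,1-dichloro-2-{[(4S)-2,2-dimethyl-1,3-dioxolan-4-yl]methyl}pent-4-yn-2-ol | C#CC[C@](O)(C(Cl)Cl)C[C@H]1COC(C)(C)O1
F2 | step 2 | (2S,4R)-4-(dichloromethyl)hept-6-yne-1,2,4-triol | C#CC[C@](O)(C(Cl)Cl)C[C@H](O)CO
F3 | step 2 | (3S,5R)-5-(dichloromethyl)-3-hydroxy-5-(prop-2-yn-1-yl)oxolan-2-one | C#CC[C@]1(C(Cl)Cl)C[C@H](O)C(=O)O1
F4 | step 5 | (3S,5S)-5-(dichloromethyl)-3-hydroxy-5-[5-(triisopropylsilyl)penta-2,4-diyn-1-yl]oxolan-2-one | CC(C)[Si](C#CC#CC[C@@]1(C(Cl)Cl)C[C@H](O)C(=O)O1)(C(C)C)C(C)C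
F5 | step 5 | (3S,5S)-5-(dichloromethyl)-3-hydroxy-5-(penta-2,4-diyn-1-yl)oxolan-2-one | C#CC#CC[C@@]1(C(Cl)Cl)C[C@H](O)C(=O)O1
F6 | step 7 | (3S,5S)-5-(3-bromoprop-2-yn-1-yl)-5-(dichloromethyl)-3-hydroxyoxolan-2-one | BrC#CC[C@@]1(C(Cl)Cl)C[C@H](O)C(=O)O1
F7 | step 7 | (1Z)-1-bromo-3-[(2R,4S)-2-(dichloromethyl)-4-hydroxy-5-oxooxolan-2-yl]prop-1-en-2-yl 2-hydroxy-4-methoxybenzoate | Br/C=C(\OC(=O)c1ccc(OC)cc1O)C[C@@]2(C(Cl)Cl)C[C@H](O)C(=O)O2
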